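**Retrosynthetic overview**

- The target quinone comes from its hydroquinone by Ag2O oxidation. The hydroquinone comes from a (3S)-isoflavan-4-ol by one hydrogenolysis that removes three benzyl ethers and the C4 oxygen, and that alcohol from a (3S)-isoflavanone.
- Key disconnection: the C3–C4 bond of the pyran ring (ring C). The isoflavanone is made from a racemic, acyclic 2-(2-aryl-2-chloroethoxy)benzoyl chloride by an intramolecular enantioconvergent Ni-catalysed reductive acyl–benzyl coupling that closes ring C and sets C3 in one operation.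
- Enabling feature: C3 is the benzylic carbon of ring B, so either enantiomer of the chloride gives the same planar, aryl-stabilised radical. C4 is the benzylic carbon of ring A ortho to O1 and can be carried as an aroyl chloride. The O1–C2 ether tether holds C3 and C4 in a 1,6 relation, so joining them closes a six-membered ring.
- The precursor comes from a ring-A salicylaldehyde (benzylation, Dakin oxidation, ortho-formylation) and a ring-B α-chloro ketone (from 2,3-dimethoxybenzoquinone) by Williamson etherification, Pinnick oxidation, NaBH4 and SOCl2.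
- Ring order: rings A and B are bought as arenes; ring C is the only ring formed.

Key step: step 11

Remark: the target is taken as the 3S enantiomer (CIP order at C3: C2 > quinonyl > C4 > H), and 2,3-dimethoxy-1,4-benzoquinone and 2-hydroxy-3,4-dimethoxybenzaldehyde are taken as purchasable.

**Route**

Step 1
Reactants: 1 2-hydroxy-3,4-dimethoxybenzaldehyde
Product: 2 2-(benzyloxy)-3,4-dimethoxybenzaldehyde
Conditions: BnBr, K2CO3, DMF, 60 °C
Reagents that add atoms: benzyl bromide, BrCc1ccccc1
Why: Williamson ether synthesis on the only phenol should install the benzyl group that later protects the C8 hydroxyl and leaves by hydrogenolysis in the last step.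

Step 2
Reactants: 2 2-(benzyloxy)-3,4-dimethoxybenzaldehyde
Product: 4 2-(benzyloxy)-3,4-dimethoxyphenol, via aryl formate 3 (not isolated)
Conditions: mCPBA, CH2Cl2, rt; then K2CO3 (cat.), MeOH, rt
Reagents that add atoms: mCPBA, OOC(=O)c1cccc(Cl)c1
Why: Baeyer–Villiger (Dakin-type) oxidation should proceed with migration of the electron-rich aryl group, and methanolysis of the formate should free the phenol that becomes O1.

Step 3
Reactants: 4 2-(benzyloxy)-3,4-dimethoxyphenol
Product: 5 3-(benzyloxy)-2-hydroxy-4,5-dimethoxybenzaldehyde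
Conditions: MgCl2, Et3N, (CH2O)n, MeCN, reflux
Reagents that add atoms: paraformaldehyde (as formaldehyde), C=O
Why: Casnati–Skattebøl ortho-formylation through the magnesium phenoxide should place the formyl carbon (the future C4) at the only free ortho position, next to the future O1.

Step 4
Reactants: 6 2,3-dimethoxy-1,4-benzoquinone
Product: 8 1,4-bis(benzyloxy)-2,3-dimethoxybenzene, via 2,3-dimethoxyhydroquinone 7 (not isolated)
Conditions: Na2S2O4, EtOAc/H2O, rt; organic phase concentrated under N2; then BnBr, K2CO3, DMF, 50 °C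
Reagents that add atoms: benzyl bromide, BrCc1ccccc1
Why: Dithionite reduction of the quinone followed by double Williamson etherification should give ring B as its hydroquinone dibenzyl ether, which can be unmasked without any oxidant touching ring A.

Step 5
Reactants: 8 1,4-bis(benzyloxy)-2,3-dimethoxybenzene
Product: 9 1,4-bis(benzyloxy)-5-bromo-2,3-dimethoxybenzene
Conditions: NBS (1.0 equiv), MeCN, 0 °C to rt
Reagents that add atoms: N-bromosuccinimide, O=C1CCC(=O)N1Br
Why: Electrophilic aromatic bromination of the tetra-alkoxybenzene should be fast and regiochemically unambiguous because the two free positions are equivalent.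

Step 6
Reactants: 9 1,4-bis(benzyloxy)-5-bromo-2,3-dimethoxybenzene; 10 2-chloro-N-methoxy-N-methylacetamide
Product: 12 1-[2,5-bis(benzyloxy)-3,4-dimethoxyphenyl]-2-chloroethan-1-one, via aryllithium 11 (not isolated)
Conditions: n-BuLi, THF, −78 °C; then 10, −78 to 0 °C; 1 M HCl
Reagents that add atoms: none
Why: Bromine–lithium exchange followed by Weinreb ketone synthesis should deliver the α-chloro ketone (C3 and C2 of the target) without over-addition, since exchange at −78 °C outruns lithiation of the benzyl ethers.

Step 7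
Reactants: 5 3-(benzyloxy)-2-hydroxy-4,5-dimethoxybenzaldehyde; 12 1-[2,5-bis(benzyloxy)-3,4-dimethoxyphenyl]-2-chloroethan-1-one
Product: 13 3-(benzyloxy)-2-{2-[2,5-bis(benzyloxy)-3,4-dimethoxyphenyl]-2-oxoethoxy}-4,5-dimethoxybenzaldehyde
Conditions: K2CO3, NaI (cat.), acetone, rt
Reagents that add atoms: none
Why: Williamson etherification at the α-halo ketone (Finkelstein-assisted SN2) should form the O1–C2 bond, and the weak base at room temperature should avoid Rap–Stoermer condensation to a benzofuran.

Step 8
Reactants: 13 keto aldehyde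
Product: 14 3-(benzyloxy)-2-{2-[2,5-bis(benzyloxy)-3,4-dimethoxyphenyl]-2-oxoethoxy}-4,5-dimethoxybenzoic acid
Conditions: NaClO2, NaH2PO4, 2-methyl-2-butene, t-BuOH/THF/H2O, 0 °C to rt
Reagents that add atoms: sodium chlorite, [Na+].[O-]Cl=O
Why: Pinnick oxidation should be aldehyde-selective and raise C4 to the acyl level, with the alkene scavenger protecting the electron-rich rings from hypochlorous acid.

Step 9
Reactants: 14 keto acid
Product: 15 rac-3-(benzyloxy)-2-{2-[2,5-bis(benzyloxy)-3,4-dimethoxyphenyl]-2-hydroxyethoxy}-4,5-dimethoxybenzoic acid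
Conditions: NaBH4 (excess), THF/MeOH, 0 °C; then dilute HCl
Reagents that add atoms: none
Why: Borohydride reduction should convert the aryl ketone to the benzylic alcohol while the carboxylate is inert, and the racemic outcome is acceptable because C3 is set only in step 11.

Step 10
Reactants: 15 rac-hydroxy acid
Product: 16 rac-3-(benzyloxy)-2-{2-[2,5-bis(benzyloxy)-3,4-dimethoxyphenyl]-2-chloroethoxy}-4,5-dimethoxybenzoyl chloride
Conditions: SOCl2 (5 equiv), DMF (cat.), CH2Cl2, 0 °C to rt; evaporate, toluene azeotrope; used crude at once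
Reagents that add atoms: thionyl chloride, ClS(Cl)=O
Why: Chlorodehydroxylation with thionyl chloride should convert the electron-rich benzylic alcohol (through its chlorosulfite, SN1/SNi) and the acid (Vilsmeier-type activation) into the two electrophiles in one operation, the benzylic chlorination being faster than lactonisation.

Step 11
Reactants: 16 rac-chloro acid chloride
Product: 17 (3S)-8-(benzyloxy)-3-[2,5-bis(benzyloxy)-3,4-dimethoxyphenyl]-6,7-dimethoxy-2,3-dihydro-4H-chromen-4-one
Conditions: NiCl2(dme) (10 mol %), chiral bis(oxazoline) L* [2,2'-(propane-2,2-diyl)bis(4,5-diphenyl-4,5-dihydrooxazole), one antipode] (12 mol %), Mn powder (3 equiv), 2,6-dimethylbenzoic acid (0.75 equiv), 3 Å MS, DMA/THF 3:7, 20 °C; 16 added by syringe pump to about 0.01 M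
Reagents that add atoms: none
Why: Proposed new method: zerovalent nickel bearing L* should add oxidatively to the aroyl chloride, the Mn-reduced acyl nickel species should abstract chlorine from the secondary benzylic chloride, and the planar ring-B-stabilised C3 radical should be recaptured by the tethered acyl nickel centre to give a seven-membered acyl(benzyl) trivalent nickel metallacycle whose C(acyl)–C(sp3) reductive elimination forms the C3–C4 bond, Mn then returning nickel to the zerovalent state. The closest known reaction type is the intermolecular Ni/bis(oxazoline)-catalysed enantioconvergent reductive coupling of acid chlorides with racemic secondary benzylic chlorides to α-aryl ketones under the same Mn/2,6-dimethylbenzoic acid conditions; new here are the ring-closing mode, the aroyl instead of alkanoyl chloride and the β-aryloxy substituent. Ring C (the dihydropyranone) closes in a formal 6-exo-trig sense, the benzylic carbon attacking the acyl carbon whose oxygen stays outside the ring, by contraction of the metallacycle; it is the only ring formed. The C3 stereocentre is catalyst-controlled: both enantiomers of 16 converge on the same radical, and the ligand antipode (fixed in a first screen of both antipodes) decides the face of radical capture and reductive elimination, aiming at 3S. The step needs cyclisation to win over oligomerisation and benzylic homocoupling, which slow addition at high dilution and the faster oxidative addition of the aroyl chloride should secure, and it needs C3 not to lose the β-aryloxy group, which a short-lived radical rather than a persistent benzylic nickel species should secure. The non-basic medium should keep the enolisable α-aryl ketone 17 from racemising.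

Step 12
Reactants: 17 (3S)-isoflavanone
Product: 18 (3S)-8-(benzyloxy)-3-[2,5-bis(benzyloxy)-3,4-dimethoxyphenyl]-6,7-dimethoxy-3,4-dihydro-2H-chromen-4-ol (both C4 epimers)
Conditions: NaBH4, CeCl3·7H2O, MeOH/THF, −78 to −40 °C
Reagents that add atoms: none
Why: Luche reduction should reduce the ketone quickly at low temperature without enolisation at C3, and the C4 epimer mixture does not matter because C4 becomes a methylene group.

Step 13
Reactants: 18 (3S)-isoflavan-4-ol
Product: 20 5-[(3S)-8-hydroxy-6,7-dimethoxy-3,4-dihydro-2H-chromen-3-yl]-2,3-dimethoxycyclohexa-2,5-diene-1,4-dione (CNP0269725.1), via hydroquinone 19 (not isolated)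
Conditions: H2 (3 bar), Pd(OH)2/C, EtOAc/EtOH, rt, no acid; filter under Ar; then Ag2O (1.5 equiv), Na2SO4, Et2O, rt
Reagents that add atoms: none
Why: Catalytic hydrogenolysis should cleave the three benzyl ethers and the C4–O bond (benzylic, activated by the para methoxy group and the ortho ring oxygen) without touching C3, and Ag2O oxidation should convert only the hydroquinone to the p-quinone because the C8 phenol has no para hydroxyl.

**Compound list**

1 | 2-hydroxy-3,4-dimethoxybenzaldehyde | O=Cc1ccc(OC)c(OC)c1O | starting material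
2 | 2-(benzyloxy)-3,4-dimethoxybenzaldehyde | O=Cc1ccc(OC)c(OC)c1OCc1ccccc1 | intermediate
3 | 2-(benzyloxy)-3,4-dimethoxyphenyl formate (not isolated) | O=COc1ccc(OC)c(OC)c1OCc1ccccc1 | intermediate
4 | 2-(benzyloxy)-3,4-dimethoxyphenol | Oc1ccc(OC)c(OC)c1OCc1ccccc1 | intermediate
5 | 3-(benzyloxy)-2-hydroxy-4,5-dimethoxybenzaldehyde | O=Cc1cc(OC)c(OC)c(OCc2ccccc2)c1O | intermediate
6 | 2,3-dimethoxy-1,4-benzoquinone | COC1=C(OC)C(=O)C=CC1=O | starting material
7 | 2,3-dimethoxybenzene-1,4-diol (not isolated) | COc1c(O)ccc(O)c1OC | intermediate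
8 | 1,4-bis(benzyloxy)-2,3-dimethoxybenzene | COc1c(OCc2ccccc2)ccc(OCc2ccccc2)c1OC | intermediate
9 | 1,4-bis(benzyloxy)-5-bromo-2,3-dimethoxybenzene | Brc1cc(OCc2ccccc2)c(OC)c(OC)c1OCc1ccccc1 | intermediate
10 | 2-chloro-N-methoxy-N-methylacetamide | ClCC(=O)N(C)OC | starting material
11 | [2,5-bis(benzyloxy)-3,4-dimethoxyphenyl]lithium (not isolated) | [Li]c1cc(OCc2ccccc2)c(OC)c(OC)c1OCc1ccccc1 | intermediate
12 | 1-[2,5-bis(benzyloxy)-3,4-dimethoxyphenyl]-2-chloroethan-1-one | O=C(CCl)c1cc(OCc2ccccc2)c(OC)c(OC)c1OCc1ccccc1 | intermediate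
13 | 3-(benzyloxy)-2-{2-[2,5-bis(benzyloxy)-3,4-dimethoxyphenyl]-2-oxoethoxy}-4,5-dimethoxybenzaldehyde | O=Cc1cc(OC)c(OC)c(OCc2ccccc2)c1OCC(=O)c1cc(OCc2ccccc2)c(OC)c(OC)c1OCc1ccccc1 | intermediate
14 | 3-(benzyloxy)-2-{2-[2,5-bis(benzyloxy)-3,4-dimethoxyphenyl]-2-oxoethoxy}-4,5-dimethoxybenzoic acid | OC(=O)c1cc(OC)c(OC)c(OCc2ccccc2)c1OCC(=O)c1cc(OCc2ccccc2)c(OC)c(OC)c1OCc1ccccc1 | intermediate
15 | rac-3-(benzyloxy)-2-{2-[2,5-bis(benzyloxy)-3,4-dimethoxyphenyl]-2-hydroxyethoxy}-4,5-dimethoxybenzoic acid | OC(=O)c1cc(OC)c(OC)c(OCc2ccccc2)c1OCC(O)c1cc(OCc2ccccc2)c(OC)c(OC)c1OCc1ccccc1 | intermediate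
16 | rac-3-(benzyloxy)-2-{2-[2,5-bis(benzyloxy)-3,4-dimethoxyphenyl]-2-chloroethoxy}-4,5-dimethoxybenzoyl chloride | ClC(=O)c1cc(OC)c(OC)c(OCc2ccccc2)c1OCC(Cl)c1cc(OCc2ccccc2)c(OC)c(OC)c1OCc1ccccc1 | intermediate
17 | (3S)-8-(benzyloxy)-3-[2,5-bis(benzyloxy)-3,4-dimethoxyphenyl]-6,7-dimethoxy-2,3-dihydro-4H-chromen-4-one | O=C1c2cc(OC)c(OC)c(OCc3ccccc3)c2OC[C@@H]1c1cc(OCc2ccccc2)c(OC)c(OC)c1OCc1ccccc1 | intermediate
18 | (3S)-8-(benzyloxy)-3-[2,5-bis(benzyloxy)-3,4-dimethoxyphenyl]-6,7-dimethoxy-3,4-dihydro-2H-chromen-4-ol, both C4 epimers | OC1c2cc(OC)c(OC)c(OCc3ccccc3)c2OC[C@@H]1c1cc(OCc2ccccc2)c(OC)c(OC)c1OCc1ccccc1 | intermediate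
19 | 2-[(3S)-8-hydroxy-6,7-dimethoxy-3,4-dihydro-2H-chromen-3-yl]-5,6-dimethoxybenzene-1,4-diol (not isolated) | C1c2cc(OC)c(OC)c(O)c2OC[C@@H]1c1cc(O)c(OC)c(OC)c1O | intermediate
20 | 5-[(3S)-8-hydroxy-6,7-dimethoxy-3,4-dihydro-2H-chromen-3-yl]-2,3-dimethoxycyclohexa-2,5-diene-1,4-dione | COC1=C(OC)C(=O)C([C@H]2COc3c(cc(OC)c(OC)c3O)C2)=CC1=O | target

**Step count and risks**

Total steps: 13. Longest linear sequence: 10 (steps 1–3 or 4–6, then steps 7–13).

Steps most likely to fail:

1. Step 11 (proposed new method). Ring closure may lose to intermolecular coupling, to hydrodechlorination or β-aryloxy loss at C3, or the cyclic radical capture may give poor enantio-induction. Fallback in known chemistry, setting out from keto aldehyde 13: an achiral triazolium-derived N-heterocyclic carbene (2-mesityl-6,7-dihydro-5H-pyrrolo[2,1-c][1,2,4]triazol-2-ium chloride, DBU, THF, rt) should effect the intramolecular crossed benzoin reaction, which again closes ring C through the C3–C4 bond, to give the racemic 3-hydroxyisoflavanone F1. SmI2 (THF/MeOH, −78 °C) should then remove the α-hydroxyl to give the racemic isoflavanone F2. Transfer hydrogenation under dynamic kinetic resolution with RuCl(p-cymene)[TsDPEN] (antipode chosen for the 3S series; HCO2H/Et3N, EtOAc, 40 °C) should funnel both enantiomers of F2 into the cis-(3S,4S)-isoflavan-4-ol F3. F3 is one C4 epimer of compound 18 and comes back to the route there, entering step 13.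

2. Step 10. The hydroxyl may attack the activated carboxyl (lactonisation), or the electron-rich benzylic chloride may ionise and eliminate during concentration. Fallback, setting out from hydroxy acid 15: deliberate Yamaguchi lactonisation (2,4,6-trichlorobenzoyl chloride, Et3N, THF; then DMAP, toluene, high dilution) should give the stable, purifiable seven-membered lactone F4. Ring-opening chlorination of F4 (SOCl2, ZnCl2 cat., CH2Cl2, 40 °C; chloride attacks the benzylic C–O carbon and the freed carboxyl becomes the acid chloride) should then give compound 16 immediately before the coupling, where the route is rejoined.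

3. Step 13. Cleavage of the C4–O bond may lag behind debenzylation, or dehydration toward the C3=C4 alkene on the catalyst followed by unselective hydrogen addition may erode the C3 configuration. Fallback, setting out from alcohol 18: ionic hydrogenation in solution (Et3SiH in large excess, CF3CO2H, CH2Cl2, −40 °C; hydride transfer to the C4 cation) should give the (3S)-tribenzyl isoflavan F5 before any deprotection. Hydrogenolysis of F5 (H2, Pd/C, EtOAc) should then give hydroquinone 19, where the route is rejoined for the Ag2O oxidation to 20.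

**Further compounds**

F1 | step 11 | rac-8-(benzyloxy)-3-[2,5-bis(benzyloxy)-3,4-dimethoxyphenyl]-3-hydroxy-6,7-dimethoxy-2,3-dihydro-4H-chromen-4-one | O=C1c2cc(OC)c(OC)c(OCc3ccccc3)c2OCC1(O)c1cc(OCc2ccccc2)c(OC)c(OC)c1OCc1ccccc1
F2 | step 11 | rac-8-(benzyloxy)-3-[2,5-bis(benzyloxy)-3,4-dimethoxyphenyl]-6,7-dimethoxy-2,3-dihydro-4H-chromen-4-one | O=C1c2cc(OC)c(OC)c(OCc3ccccc3)c2OCC1c1cc(OCc2ccccc2)c(OC)c(OC)c1OCc1ccccc1
F3 | step 11 | (3S,4S)-8-(benzyloxy)-3-[2,5-bis(benzyloxy)-3,4-dimethoxyphenyl]-6,7-dimethoxy-3,4-dihydro-2H-chromen-4-ol (cis) | O[C@@H]1c2cc(OC)c(OC)c(OCc3ccccc3)c2OC[C@@H]1c1cc(OCc2ccccc2)c(OC)c(OC)c1OCc1ccccc1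
F4 | step 10 | rac-9-(benzyloxy)-3-[2,5-bis(benzyloxy)-3,4-dimethoxyphenyl]-7,8-dimethoxy-2,3-dihydro-5H-1,4-benzodioxepin-5-one | O=C1OC(c2cc(OCc3ccccc3)c(OC)c(OC)c2OCc2ccccc2)COc2c(OCc3ccccc3)c(OC)c(OC)cc12
F5 | step 13 | (3S)-8-(benzyloxy)-3-[2,5-bis(benzyloxy)-3,4-dimethoxyphenyl]-6,7-dimethoxy-3,4-dihydro-2H-chromene | C1c2cc(OC)c(OC)c(OCc3ccccc3)c2OC[C@@H]1c1cc(OCc2ccccc2)c(OC)c(OC)c1OCc1ccccc1
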